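**Retrosynthetic overview**
- The target comes from the all-trans 2-aryl-4-aroyl-tetrahydrofuran-3-carbaldehyde (phenols as silyl ethers). The last operations are CHO → CH2OH and desilylation.
- The tetrahydrofuran (second ring formed) comes from an ionic seven-to-five ring contraction of a 2-aryl-5-aroyl-4,5-dihydro-1,3-dioxepine. The acetal C–O bond breaks, and the enol carbon closes on the oxocarbenium carbon (C2–C3 bond). A chiral counter-anion fixes C2, and C3/C4 follow by equilibration.
- The vinyl acetal comes from deconjugation of its 4,7-dihydro enone isomer. That isomer comes from acetalisation (first ring formed) of O-silyl vanillin with an enone carrying two cis CH2O arms.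
- The enone comes from syn hydroacylation of but-2-yne-1,4-diol (as its bis-TMS ether) with O-silyl syringaldehyde.
- Syringaldehyde comes from p-cresol (Br2, then NaOMe/CuCl). Vanillin comes from catechol (MeI, then glyoxylic acid).

**Assumption:** the sense of induction of the new catalyst in step 10 cannot be known in advance. The catalyst enantiomer that delivers 2S is chosen by trial.

**Numbering and abbreviations**
- Tetrahydrofuran: O1, C2 (guaiacyl), C3 (CH2OH or CHO), C4 (aroyl), C5 (CH2). The target is the all-trans (2S,3R,4S) isomer.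
- Dioxepine: O1, C2 (acetal), O3, C4 to C7.
- TBS = tert-butyldimethylsilyl; TMS = trimethylsilyl.
- IDPi = HN[P(=NSO2CF3)(diolate)]2, where each diolate is the same enantiomer of 3,3'-bis[3,5-bis(trifluoromethyl)phenyl]-1,1'-binaphthyl-2,2'-diolate.

**Step 1**
Reactants: 1 p-cresol (4-methylphenol)
Product: 4 3,5-dibromo-4-hydroxybenzaldehyde, via 2,6-dibromo-4-methylphenol 2 (not isolated), via 2,6-dibromo-4-(dibromomethyl)phenol 3 (not isolated)
Conditions: Br2 (2.05 equiv), o-dichlorobenzene, 35 °C; Br2 (2.05 equiv), 155 °C; then H2O, 100 °C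
Reagents that add atoms: bromine BrBr; water O
Why: Electrophilic aromatic bromination at both positions ortho to the phenol, thermal benzylic dibromination of the deactivated ring and hydrolysis of the benzal bromide form an established technical sequence that creates no stereocentre.

**Step 2**
Reactants: 4 3,5-dibromo-4-hydroxybenzaldehyde
Product: 5 syringaldehyde (4-hydroxy-3,5-dimethoxybenzaldehyde)
Conditions: NaOMe (4 equiv), CuCl (0.2 equiv), DMF/MeOH, 115 °C; then aq HCl
Reagents that add atoms: sodium methoxide C[O-].[Na+]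
Why: Copper-catalysed Ullmann-type methoxylation replaces both aryl bromides, and the phenoxide formed in situ shields the aldehyde from base-induced side reactions.

**Step 3**
Reactants: 5 syringaldehyde
Product: 6 4-(tert-butyldimethylsilyloxy)-3,5-dimethoxybenzaldehyde
Conditions: TBSCl (1.2 equiv), imidazole (2.5 equiv), DMF, 23 °C
Reagents that add atoms: tert-butyldimethylsilyl chloride CC(C)(C)[Si](C)(C)Cl
Why: Imidazole-promoted silyl ether formation masks the acidic phenol, which would otherwise protonate the organonickel intermediates and the amide base used later.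

**Step 4**
Reactants: 7 but-2-yne-1,4-diol; 6 4-(tert-butyldimethylsilyloxy)-3,5-dimethoxybenzaldehyde
Product: 9 (E)-1-[4-(TBSO)-3,5-dimethoxyphenyl]-4-(trimethylsilyloxy)-2-[(trimethylsilyloxy)methyl]but-2-en-1-one (both CH2OTMS arms cis), via 1,4-bis(trimethylsilyloxy)but-2-yne 8 (not isolated)
Conditions: 7, (Me3Si)2NH (1.05 equiv), neat, 120 °C, volatiles removed in vacuo; then 6, Ni(cod)2 (10 mol%), P(n-C8H17)3 (20 mol%), THF, 100 °C (sealed)
Reagents that add atoms: hexamethyldisilazane C[Si](C)(C)N[Si](C)(C)C
Why: After O-silylation, nickel-catalysed intermolecular alkyne hydroacylation proceeds by oxidative cyclisation of alkyne and aldehyde on zerovalent nickel, β-hydride elimination and C–H reductive elimination, so no acyl metal hydride can decarbonylate, the symmetrical alkyne raises no regiochemical question, and syn addition places the two CH2O arms cis as the seven-membered acetal requires.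

**Step 5**
Reactants: 10 catechol
Product: 11 guaiacol (2-methoxyphenol)
Conditions: MeI (1.0 equiv), K2CO3 (1.0 equiv), catechol (1.5 equiv), acetone, reflux
Reagents that add atoms: iodomethane CI
Why: Williamson mono-O-methylation with catechol in excess keeps veratrole formation low, and guaiacol is separated from catechol and veratrole by extraction and distillation.

**Step 6**
Reactants: 11 guaiacol; 12 glyoxylic acid
Product: 15 vanillin (4-hydroxy-3-methoxybenzaldehyde), via 4-hydroxy-3-methoxymandelic acid 13 (not isolated), via 4-hydroxy-3-methoxyphenylglyoxylic acid 14 (not isolated)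
Conditions: 12 (50% aq), NaOH, H2O, 30 °C; then air, CuSO4 (5 mol%), NaOH, 95 °C; then H2SO4 to pH 3
Reagents that add atoms: none
Why: Para-selective electrophilic hydroxyalkylation of the phenoxide by glyoxylate followed by aerobic oxidation and decarboxylation of the aryl glyoxylic acid is the technical vanillin process, and the racemic carbinol centre of 13 is destroyed.

**Step 7**
Reactants: 15 vanillin
Product: 16 4-(tert-butyldimethylsilyloxy)-3-methoxybenzaldehyde
Conditions: TBSCl (1.2 equiv), imidazole (2.5 equiv), DMF, 23 °C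
Reagents that add atoms: tert-butyldimethylsilyl chloride CC(C)(C)[Si](C)(C)Cl
Why: Silyl ether formation prevents the phenoxide-assisted hydrolysis that makes acetals of free 4-hydroxybenzaldehydes unmanageable.

**Step 8**
Reactants: 9 enone bis-TMS ether; 16 4-(tert-butyldimethylsilyloxy)-3-methoxybenzaldehyde
Product: 17 racemic 2-[4-(TBSO)-3-methoxyphenyl]-5-[4-(TBSO)-3,5-dimethoxybenzoyl]-4,7-dihydro-1,3-dioxepine
Conditions: Me3SiOTf (5 mol%), CH2Cl2 (0.05 M), −78 → −30 °C; pyridine quench
Reagents that add atoms: none
Why: Noyori acetalisation of the aldehyde with the bis-TMS ether is driven by formation of hexamethyldisiloxane, runs without water or heat, and is helped by the cis alkene that preorganises the seven-membered ring, while the acetal stereocentre formed is racemic and is erased in step 10.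

**Step 9**
Reactants: 17 4,7-dihydro-1,3-dioxepine enone
Product: 19 2-[4-(TBSO)-3-methoxyphenyl]-5-[4-(TBSO)-3,5-dimethoxybenzoyl]-4,5-dihydro-1,3-dioxepine (racemic; 2,5-cis/trans mixture), via lithium dienolate 18 (not isolated)
Conditions: LiN(SiMe3)2 (1.1 equiv), THF, −78 °C, 20 min; cannulated into AcOH (3 equiv)/THF, −78 °C; used without chromatography
Reagents that add atoms: none
Why: Kinetic deconjugation removes the only vinylogously acidic protons (C7–H), and the extended enolate is protonated fastest at its α-carbon C5, which gives the β,γ-unsaturated ketone whose alkene is now the vinyl acetal, and neither new stereocentre matters because both are erased or equilibrated in step 10.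

**Step 10**
Reactants: 19 4,5-dihydro-1,3-dioxepine (vinyl acetal)
Product: 21 (2S,3S,4S)-2-[4-(TBSO)-3-methoxyphenyl]-4-[4-(TBSO)-3,5-dimethoxybenzoyl]tetrahydrofuran-3-carbaldehyde (all-trans), via 2S-configured C3/C4 epimer mixture 20 (not isolated)
Conditions: IDPi (5 mol%, the enantiomer that gives the 2S product), 5 Å MS, toluene, −60 °C, 48 h; then DBU (0.3 equiv), −60 → 23 °C, 12 h
Reagents that add atoms: none
Why: Proposed new method: a catalytic enantioselective, stereoconvergent vinyl-acetal ring contraction (ionic, stepwise oxa-Petasis–Ferrier-type O-to-C transposition) in which the confined strong acid protonates the vinylic acetal oxygen O1 (an enol is the better leaving group), C2–O1 heterolysis erases the acetal stereocentre and gives an (E)-aryl oxocarbenium ion in a contact ion pair with the chiral anion that also hydrogen-bonds the liberated (Z)-enol, and 5-(enolexo) aldol-type attack of C6 on the Si face of the oxocarbenium carbon forms the C2–C3 bond and the tetrahydrofuran and sets 2S under catalyst control for both enantiomers of 19; A(1,3) strain in the (Z)-enol places the formyl carbon trans to the aroyl group, so one enantiomer of 19 gives the all-trans aldehyde directly and the other its C3,C4-bis-epimer, and DBU then equilibrates the two carbonyl-flanked centres to the all-trans isomer while C2 stays fixed (it is not enolisable, and either β-elimination would be the reverse of a disfavoured 5-endo-trig closure); the closest known reaction types are the achiral Lewis acid promoted ring contraction of 4,5-dihydro-1,3-dioxepines to tetrahydrofuran-3-carbaldehydes, the chiral phosphoric acid catalysed aza-Petasis–Ferrier rearrangement of racemic hemiaminal vinyl ethers, and imidodiphosphorimidate catalysed additions to oxocarbenium ion pairs.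

**Step 11**
Reactants: 21 all-trans keto aldehyde
Product: 23 target CNP0169680.1 (2S,3R,4S; all-trans), via bis-TBS alcohol 22 (not isolated)
Conditions: NaBH4 (1.0 equiv), CH2Cl2/MeOH 7:3, −78 °C; AcOH quench; then KHF2 (5 equiv), MeOH, 23 °C
Reagents that add atoms: none
Why: Chemoselective low-temperature borohydride reduction takes the unhindered aldehyde far faster than the α-branched, electron-rich aryl ketone, and bifluoride desilylation of the two phenolic TBS ethers is nearly neutral, so no stereocentre is made or scrambled and the 3,4-trans geometry prevents hemiketal formation.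

**Compound list**
1 | p-cresol | Cc1ccc(O)cc1 | starting material
2 | 2,6-dibromo-4-methylphenol | Cc1cc(Br)c(O)c(Br)c1 | intermediate
3 | 2,6-dibromo-4-(dibromomethyl)phenol | BrC(Br)c1cc(Br)c(O)c(Br)c1 | intermediate
4 | 3,5-dibromo-4-hydroxybenzaldehyde | O=Cc1cc(Br)c(O)c(Br)c1 | intermediate
5 | syringaldehyde | COc1cc(C=O)cc(OC)c1O | intermediate
6 | 4-(tert-butyldimethylsilyloxy)-3,5-dimethoxybenzaldehyde | COc1cc(C=O)cc(OC)c1O[Si](C)(C)C(C)(C)C | intermediate
7 | but-2-yne-1,4-diol | OCC#CCO | starting material
8 | 1,4-bis(trimethylsilyloxy)but-2-yne | C[Si](C)(C)OCC#CCO[Si](C)(C)C | intermediate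
9 | (E)-enone bis-TMS ether, CH2O arms cis | COc1cc(cc(OC)c1O[Si](C)(C)C(C)(C)C)C(=O)/C(CO[Si](C)(C)C)=C/CO[Si](C)(C)C | intermediate
10 | catechol | Oc1ccccc1O | starting material
11 | guaiacol | COc1ccccc1O | intermediate
12 | glyoxylic acid | O=CC(=O)O | starting material
13 | 4-hydroxy-3-methoxymandelic acid (racemic) | COc1cc(C(O)C(=O)O)ccc1O | intermediate
14 | 4-hydroxy-3-methoxyphenylglyoxylic acid | COc1cc(C(=O)C(=O)O)ccc1O | intermediate
15 | vanillin | COc1cc(C=O)ccc1O | intermediate
16 | 4-(tert-butyldimethylsilyloxy)-3-methoxybenzaldehyde | COc1cc(C=O)ccc1O[Si](C)(C)C(C)(C)C | intermediate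
17 | 2-aryl-5-aroyl-4,7-dihydro-1,3-dioxepine (racemic at C2) | COc1cc(C2OCC=C(CO2)C(=O)c3cc(OC)c(O[Si](C)(C)C(C)(C)C)c(OC)c3)ccc1O[Si](C)(C)C(C)(C)C | intermediate
18 | lithium dienolate of 17 (enolate geometry not defined) | [Li+].COc1cc(C2OCC(C=CO2)=C([O-])c3cc(OC)c(O[Si](C)(C)C(C)(C)C)c(OC)c3)ccc1O[Si](C)(C)C(C)(C)C | intermediate
19 | 2-aryl-5-aroyl-4,5-dihydro-1,3-dioxepine (racemic, 2,5-cis/trans mixture) | COc1cc(C2OCC(C=CO2)C(=O)c3cc(OC)c(O[Si](C)(C)C(C)(C)C)c(OC)c3)ccc1O[Si](C)(C)C(C)(C)C | intermediate
20 | (2S)-keto aldehyde, mixture of the (3S,4S) and (3R,4R) isomers | COc1cc([C@H]2OCC(C(=O)c3cc(OC)c(O[Si](C)(C)C(C)(C)C)c(OC)c3)C2C=O)ccc1O[Si](C)(C)C(C)(C)C | intermediate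
21 | (2S,3S,4S) all-trans keto aldehyde bis-TBS ether | COc1cc([C@H]2OC[C@@H](C(=O)c3cc(OC)c(O[Si](C)(C)C(C)(C)C)c(OC)c3)[C@@H]2C=O)ccc1O[Si](C)(C)C(C)(C)C | intermediate
22 | (2S,3R,4S) keto alcohol bis-TBS ether | COc1cc([C@H]2OC[C@@H](C(=O)c3cc(OC)c(O[Si](C)(C)C(C)(C)C)c(OC)c3)[C@@H]2CO)ccc1O[Si](C)(C)C(C)(C)C | intermediate
23 | (4-hydroxy-3,5-dimethoxyphenyl)[(3S,4R,5S)-5-(4-hydroxy-3-methoxyphenyl)-4-(hydroxymethyl)oxolan-3-yl]methanone | COc1cc([C@H]2OC[C@@H](C(=O)c3cc(OC)c(O)c(OC)c3)[C@@H]2CO)ccc1O | target

**Total step count:** 11.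
**Longest linear sequence:** 8 (steps 1, 2, 3, 4, 8, 9, 10, 11).

**Steps most likely to fail**

*Step 10 (the new reaction).*
- Risks: weak facial control for the enantiomer of 19 that must close 2,3-cis, reversible closure, hydrolysis by traces of water, and acid-induced reconjugation.
- The fallback uses only known chemistry. It sets out from 19 and comes back to the route at 23.
- The established achiral version of the ring contraction (Me3SiOTf, CH2Cl2, −78 to 0 °C) followed by DBU equilibration gives the racemic all-trans keto aldehyde F1.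
- NaBH4 in CH2Cl2/MeOH at −78 °C gives the racemic keto alcohol F2.
- Acylation with (1S)-camphanoyl chloride (pyridine, DMAP, CH2Cl2) gives the (2S,3R,4S)-camphanate F3 and the (2R,3S,4R)-camphanate F4, which are separated by crystallisation or chromatography.
- K2CO3 in MeOH removes the camphanoyl group and both aryl silyl ethers from F3 and delivers 23.

*Step 4 (hydroacylation).*
- Risks: alkyne oligomerisation at 100 °C, slow β-hydride elimination from the nickelacycle, and loss of a propargylic silyloxy group.
- The fallback sets out from 6 and 8 and comes back at 9.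
- It splits the redox-neutral coupling into a reductive coupling and an oxidation. Ni(cod)2 (10 mol%), P(n-Bu)3 (20 mol%) and Et3B (2 equiv) in toluene at 23 °C turn the nickelacycle over with a terminal reductant and give the racemic (E)-allylic alcohol F5.
- MnO2 in CH2Cl2 then oxidises F5, which is both allylic and benzylic, to 9.

*Step 9 (deconjugation).*
- Risks: E1cB loss of the C4–O3 alkoxide from the dienolate, γ-protonation back to 17, and reconjugation on handling.
- The fallback sets out from 17 and comes back at 19. It moves the alkene while the carbonyl group is switched off.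
- i-Bu2AlH (toluene, −78 °C) reduces the enone 1,2 to the allylic alcohol F6.
- A nickel hydride made from NiBr2(dppb) and LiBHEt3 (THF, 23 °C, one further equivalent of LiBHEt3 for the hydroxyl group) isomerises the allyl ether to the vinyl acetal. This is known for 5-substituted 4,7-dihydro-1,3-dioxepines, and it gives the 4,5-dihydro carbinol F7.
- Dess–Martin periodinane buffered with pyridine (CH2Cl2, 0 °C) oxidises F7 to 19 without base or acid.

**Further compounds**
F1 | step 10 | racemic all-trans keto aldehyde bis-TBS ether (1:1 pair of enantiomers) | COc1cc([C@H]2OC[C@@H](C(=O)c3cc(OC)c(O[Si](C)(C)C(C)(C)C)c(OC)c3)[C@@H]2C=O)ccc1O[Si](C)(C)C(C)(C)C.COc1cc([C@@H]2OC[C@H](C(=O)c3cc(OC)c(O[Si](C)(C)C(C)(C)C)c(OC)c3)[C@H]2C=O)ccc1O[Si](C)(C)C(C)(C)C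
F2 | step 10 | racemic all-trans keto alcohol bis-TBS ether (1:1 pair of enantiomers) | COc1cc([C@H]2OC[C@@H](C(=O)c3cc(OC)c(O[Si](C)(C)C(C)(C)C)c(OC)c3)[C@@H]2CO)ccc1O[Si](C)(C)C(C)(C)C.COc1cc([C@@H]2OC[C@H](C(=O)c3cc(OC)c(O[Si](C)(C)C(C)(C)C)c(OC)c3)[C@H]2CO)ccc1O[Si](C)(C)C(C)(C)C
F3 | step 10 | (1S)-camphanate of the (2S,3R,4S) alcohol | COc1cc([C@H]2OC[C@@H](C(=O)c3cc(OC)c(O[Si](C)(C)C(C)(C)C)c(OC)c3)[C@@H]2COC(=O)[C@@]45CC[C@@](C)(C(=O)O4)C5(C)C)ccc1O[Si](C)(C)C(C)(C)C
F4 | step 10 | (1S)-camphanate of the (2R,3S,4R) alcohol | COc1cc([C@@H]2OC[C@H](C(=O)c3cc(OC)c(O[Si](C)(C)C(C)(C)C)c(OC)c3)[C@H]2COC(=O)[C@@]45CC[C@@](C)(C(=O)O4)C5(C)C)ccc1O[Si](C)(C)C(C)(C)C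
F5 | step 4 | racemic (E)-1-[4-(TBSO)-3,5-dimethoxyphenyl]-4-(trimethylsilyloxy)-2-[(trimethylsilyloxy)methyl]but-2-en-1-ol | COc1cc(cc(OC)c1O[Si](C)(C)C(C)(C)C)C(O)/C(CO[Si](C)(C)C)=C/CO[Si](C)(C)C
F6 | step 9 | 2-aryl-5-[aryl(hydroxy)methyl]-4,7-dihydro-1,3-dioxepine (racemic diastereomer mixture) | COc1cc(C2OCC=C(CO2)C(O)c3cc(OC)c(O[Si](C)(C)C(C)(C)C)c(OC)c3)ccc1O[Si](C)(C)C(C)(C)C
F7 | step 9 | 2-aryl-5-[aryl(hydroxy)methyl]-4,5-dihydro-1,3-dioxepine (racemic diastereomer mixture) | COc1cc(C2OCC(C=CO2)C(O)c3cc(OC)c(O[Si](C)(C)C(C)(C)C)c(OC)c3)ccc1O[Si](C)(C)C(C)(C)C
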